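The route rests on cutting the furan double bond C2'=C3' (benzofuran atoms primed, flavan atoms unprimed), the link between crowded flavan C8 and the benzofuran. C2' is unmasked as the carbonyl of a flavan-8-carboxylic ester and C3' as a formyl group on C3a', the two held together by the aryl ester oxygen O1'. Low-valent titanium then couples these two electrophilic carbons reductively, closing the furan ring and forming the only new skeletal bond in one operation, remote from the C2 stereocentre inherited from alpinetin. The precursor is the 2-formylaryl ester of (2S)-7-benzyloxy-5-methoxyflavan-8-carboxylic acid, made by plain acylation of a salicylaldehyde derived from 3-methoxy-2-methylphenol.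

Key step: step 9

Remark: natural (−)-alpinetin is taken to be the (2S) enantiomer of high optical purity; its C2 centre is carried through unchanged, and the descriptor stays (S) in every flavan of the route.

Step 1
Reactants: 1 alpinetin [(2S)-7-hydroxy-5-methoxyflavanone]
Product: 2 (2S)-7-benzyloxy-5-methoxyflavanone
Conditions: BnOH, PPh3, DIAD, THF, 0 °C to rt
Reagents that add atoms: benzyl alcohol, OCc1ccccc1
Why: Mitsunobu etherification of the acidic para-acyl phenol (the only OH group) runs under essentially neutral conditions, so the base-sensitive flavanone should not racemise at C2 by ring opening to the chalcone.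

Step 2
Reactants: 2 (2S)-7-benzyloxy-5-methoxyflavanone
Product: 4 (2S)-7-benzyloxy-5-methoxyflavan, via cis-flavan-4-ol 3 (not isolated)
Conditions: NaBH4, THF–MeOH, 0 °C; aqueous work-up, crude 3 used directly; then Et3SiH (5 equiv), TFA (5 equiv), CH2Cl2, −20 to 0 °C
Reagents that add atoms: none
Why: Hydride reduction of the aryl ketone followed by ionic hydrogenation (silane/acid deoxygenation) of the benzylic alcohol should work because the C4 cation is strongly stabilised by the 5- and 7-alkoxy groups and is trapped by excess silane, while C2 is not involved and the transient C4 centre disappears.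

Step 3
Reactants: 4 (2S)-7-benzyloxy-5-methoxyflavan
Product: 5 (2S)-7-benzyloxy-8-bromo-5-methoxyflavan
Conditions: NBS (1.0 equiv), CH2Cl2, −78 to 0 °C, dark
Reagents that add atoms: N-bromosuccinimide, O=C1CCC(=O)N1Br
Why: Electrophilic aromatic bromination of the phloroglucinol-type ring A should favour C8, which lies between the benzyloxy group and the tied-back ring oxygen O1 and is less shielded than C6 between two freely rotating alkoxy groups, the usual outcome for 5,7-di-O-alkylflavans with NBS.

Step 4
Reactants: 5 (2S)-7-benzyloxy-8-bromo-5-methoxyflavan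
Product: 7 (2S)-7-benzyloxy-5-methoxyflavan-8-carboxylic acid, via 8-lithioflavan 6 (not isolated)
Conditions: t-BuLi (2.1 equiv), THF, −78 °C, 15 min; dry CO2 gas, −78 °C to rt; aqueous HCl
Reagents that add atoms: carbon dioxide, O=C=O; tert-butyllithium, [Li]C(C)(C)C (lithium of intermediate 6 only)
Why: Bromine–lithium exchange at −78 °C is far faster than deprotonation of the benzylic OCH2 or C2–H, and carboxylation of a 2,6-dialkoxyaryllithium with CO2 is a standard way to a hindered benzoic acid.

Step 5
Reactants: 8 3-methoxy-2-methylphenol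
Product: 9 triisopropyl(3-methoxy-2-methylphenoxy)silane
Conditions: TIPSCl, imidazole, DMF, rt
Reagents that add atoms: chlorotriisopropylsilane, CC(C)[Si](Cl)(C(C)C)C(C)C
Why: Silylation of a phenol (substitution at silicon) is routine, and the bulky silyl ether masks the future 6'-OH, survives all later steps and later steers the formylation.

Step 6
Reactants: 9 triisopropyl(3-methoxy-2-methylphenoxy)silane
Product: 11 3-methoxy-4-methyl-5-(triisopropylsilyloxy)phenol, via arylboronic pinacol ester 10 (not isolated)
Conditions: [Ir(OMe)(cod)]2 (1.5 mol %), 4,4'-di-tert-butyl-2,2'-bipyridine (3 mol %), B2pin2 (1.0 equiv), THF, 80 °C, sealed; evaporate; KHSO5 (Oxone), acetone–H2O, rt, 10 min; NaHSO3 quench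
Reagents that add atoms: bis(pinacolato)diboron, CC1(C)OB(OC1(C)C)B1OC(C)(C)C(C)(C)O1 (boron of intermediate 10 only); potassium peroxymonosulfate, [K+].OOS(=O)(=O)[O-]
Why: Iridium-catalysed aromatic C–H borylation is sterically governed and should occur only at C5, the one C–H with no ortho substituent, and oxidation of the C–B bond (1,2-aryl shift from boron to oxygen) gives the phenol in the same pot.

Step 7
Reactants: 11 3-methoxy-4-methyl-5-(triisopropylsilyloxy)phenol
Product: 12 2-hydroxy-6-methoxy-5-methyl-4-(triisopropylsilyloxy)benzaldehyde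
Conditions: MgCl2 (anhydrous), Et3N, (CH2O)n, MeCN, reflux; dilute HCl work-up
Reagents that add atoms: paraformaldehyde (as formaldehyde), C=O
Why: Magnesium-mediated ortho-formylation of phenols delivers formaldehyde within the magnesium phenoxide to an ortho carbon only, and of the two ortho positions the one beside the small methoxy group should react in preference to the one shielded by the triisopropylsilyloxy group.

Step 8
Reactants: 7 (2S)-7-benzyloxy-5-methoxyflavan-8-carboxylic acid; 12 2-hydroxy-6-methoxy-5-methyl-4-(triisopropylsilyloxy)benzaldehyde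
Product: 14 2-formyl-3-methoxy-4-methyl-5-(triisopropylsilyloxy)phenyl (2S)-7-benzyloxy-5-methoxyflavan-8-carboxylate, via acid chloride 13 (not isolated)
Conditions: (COCl)2, DMF (cat.), CH2Cl2, 0 °C to rt; evaporate; then 12, Et3N, DMAP, CH2Cl2, 0 °C to rt
Reagents that add atoms: oxalyl chloride, O=C(Cl)C(=O)Cl (chlorine of intermediate 13 only)
Why: Acylation of a phenol by an acid chloride under nucleophilic catalysis by DMAP is chosen because the 2,6-dioxygenated acid is too hindered for milder activation, while the phenoxide of 12 is a small and good nucleophile.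

Step 9
Reactants: 14 2-formyl-3-methoxy-4-methyl-5-(triisopropylsilyloxy)phenyl (2S)-7-benzyloxy-5-methoxyflavan-8-carboxylate
Product: 15 2-[(2S)-7-benzyloxy-5-methoxyflavan-8-yl]-4-methoxy-5-methyl-6-(triisopropylsilyloxy)benzofuran
Conditions: TiCl3 (8 equiv), Zn dust (16 equiv), DME, reflux, 2 h, argon; then 14 in DME added over 8–10 h by syringe pump (final concentration about 0.005 M), reflux; filtration through silica
Reagents that add atoms: none
Why: Low-valent titanium made from TiCl3 and zinc transfers an electron to the aldehyde, the more easily reduced carbonyl group, and the titanium-bound ketyl at the future C3' adds to the carbonyl carbon of the neighbouring aryl ester (future C2'); further reduction gives a titanium diolate that is deoxygenated on the oxophilic metal to the C2'=C3' double bond, helped by the gain of furan aromaticity. The closest known reaction type is the McMurry-type titanium-mediated oxo-ester cyclisation of 2-acyloxyaryl carbonyl compounds to benzofurans. The furan ring closes in a 5-exo-trig mode, the attacked ester C=O lying outside the five-membered ring built from O1', C7a', C3a', C3' and C2'. No stereocentre is created, and the remote C2 centre bears no acidic or reducible group and is not touched. The step needs selectivity for intramolecular ketyl–ester coupling over pinacol or alkene formation between two aldehydes and over plain reduction; this is secured by the ortho ester tether that holds the two carbonyl carbons in a 1,5-relationship, by slow addition at high dilution, and by the 2,6-dioxygenated aroyl group, which shields the ester from everything but the templated attack. The benzyl ether, the aryl silyl ether and the methyl ethers should not be reduced by this reagent.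

Step 10
Reactants: 15 2-[(2S)-7-benzyloxy-5-methoxyflavan-8-yl]-4-methoxy-5-methyl-6-(triisopropylsilyloxy)benzofuran
Product: 16 2-[(2S)-7-benzyloxy-5-methoxyflavan-8-yl]-4-methoxy-5-methylbenzofuran-6-ol
Conditions: Bu4NF, AcOH (1:1), THF, 0 °C
Reagents that add atoms: none
Why: Fluoride-induced desilylation of an aryl silyl ether is fast and selective, acetic acid buffers the phenoxide, and the benzyl ether, the methyl ethers and the flavan ring are inert.

Step 11
Reactants: 16 2-[(2S)-7-benzyloxy-5-methoxyflavan-8-yl]-4-methoxy-5-methylbenzofuran-6-ol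
Product: 17 (2S)-8-(6-hydroxy-4-methoxy-5-methylbenzofuran-2-yl)-5-methoxyflavan-7-ol (target)
Conditions: H2 (1 atm), 10% Pd/C, EtOAc–MeOH, rt
Reagents that add atoms: none
Why: Catalytic hydrogenolysis of the aryl benzyl ether should be much faster than reduction of the aromatic furan ring or cleavage of the cyclic benzylic C2–O1 bond under these mild neutral conditions, so the (2S) centre is kept.

Compound list
1 | alpinetin, (2S)-7-hydroxy-5-methoxyflavanone | COc1cc(O)cc2c1C(=O)C[C@@H](c1ccccc1)O2 | starting material
2 | (2S)-7-benzyloxy-5-methoxyflavanone | COc1cc(OCc3ccccc3)cc2c1C(=O)C[C@@H](c1ccccc1)O2 | intermediate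
3 | (2S,4S)-7-benzyloxy-5-methoxyflavan-4-ol (2,4-cis, expected major isomer; C4 configuration is irrelevant) | COc1cc(OCc3ccccc3)cc2c1[C@@H](O)C[C@@H](c1ccccc1)O2 | intermediate (not isolated)
4 | (2S)-7-benzyloxy-5-methoxyflavan | COc1cc(OCc3ccccc3)cc2c1CC[C@@H](c1ccccc1)O2 | intermediate
5 | (2S)-7-benzyloxy-8-bromo-5-methoxyflavan | COc1cc(OCc3ccccc3)c(Br)c2c1CC[C@@H](c1ccccc1)O2 | intermediate
6 | [(2S)-7-benzyloxy-5-methoxyflavan-8-yl]lithium | COc1cc(OCc3ccccc3)c([Li])c2c1CC[C@@H](c1ccccc1)O2 | intermediate (not isolated)
7 | (2S)-7-benzyloxy-5-methoxyflavan-8-carboxylic acid | COc1cc(OCc3ccccc3)c(C(=O)O)c2c1CC[C@@H](c1ccccc1)O2 | intermediate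
8 | 3-methoxy-2-methylphenol | COc1cccc(O)c1C | starting material
9 | triisopropyl(3-methoxy-2-methylphenoxy)silane | COc1cccc(O[Si](C(C)C)(C(C)C)C(C)C)c1C | intermediate
10 | 2-[3-methoxy-4-methyl-5-(triisopropylsilyloxy)phenyl]-4,4,5,5-tetramethyl-1,3,2-dioxaborolane | COc1cc(B2OC(C)(C)C(C)(C)O2)cc(O[Si](C(C)C)(C(C)C)C(C)C)c1C | intermediate (not isolated)
11 | 3-methoxy-4-methyl-5-(triisopropylsilyloxy)phenol | COc1cc(O)cc(O[Si](C(C)C)(C(C)C)C(C)C)c1C | intermediate
12 | 2-hydroxy-6-methoxy-5-methyl-4-(triisopropylsilyloxy)benzaldehyde | COc1c(C)c(O[Si](C(C)C)(C(C)C)C(C)C)cc(O)c1C=O | intermediate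
13 | (2S)-7-benzyloxy-5-methoxyflavan-8-carbonyl chloride | COc1cc(OCc3ccccc3)c(C(=O)Cl)c2c1CC[C@@H](c1ccccc1)O2 | intermediate (not isolated)
14 | 2-formyl-3-methoxy-4-methyl-5-(triisopropylsilyloxy)phenyl (2S)-7-benzyloxy-5-methoxyflavan-8-carboxylate | COc1cc(OCc5ccccc5)c(C(=O)Oc3cc(O[Si](C(C)C)(C(C)C)C(C)C)c(C)c(OC)c3C=O)c2c1CC[C@@H](c1ccccc1)O2 | intermediate (precursor of the key step)
15 | 2-[(2S)-7-benzyloxy-5-methoxyflavan-8-yl]-4-methoxy-5-methyl-6-(triisopropylsilyloxy)benzofuran | COc1cc(OCc5ccccc5)c(-c3cc4c(OC)c(C)c(O[Si](C(C)C)(C(C)C)C(C)C)cc4o3)c2c1CC[C@@H](c1ccccc1)O2 | intermediate (product of the key step)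
16 | 2-[(2S)-7-benzyloxy-5-methoxyflavan-8-yl]-4-methoxy-5-methylbenzofuran-6-ol | COc1cc(OCc5ccccc5)c(-c3cc4c(OC)c(C)c(O)cc4o3)c2c1CC[C@@H](c1ccccc1)O2 | intermediate
17 | (2S)-8-(6-hydroxy-4-methoxy-5-methylbenzofuran-2-yl)-5-methoxyflavan-7-ol | COc1cc(O)c(-c2cc3c(OC)c(C)c(O)cc3o2)c2c1CC[C@@H](c1ccccc1)O2 | target

Total step count: 11. Longest linear sequence: 8 steps (steps 1–4 and 8–11, from alpinetin); the salicylaldehyde branch is 3 steps (steps 5–7).

Steps most likely to fail

Step 9. Two aldehyde molecules may couple with each other (pinacol or stilbene formation), the aldehyde may simply be reduced, or the aryl ester may be cleaved before the ring closes. The fallback forms the same C2'=C3' bond by an intramolecular Wittig reaction on the ester carbonyl. It sets out from salicylaldehyde 12 and uses acid chloride 13 prepared as in step 8. Reduction of 12 with NaBH4 in MeOH at 0 °C would give 2-(hydroxymethyl)-3-methoxy-4-methyl-5-(triisopropylsilyloxy)phenol F1. Treatment with PPh3·HBr in MeCN at rt to 60 °C would give [2-hydroxy-6-methoxy-5-methyl-4-(triisopropylsilyloxy)benzyl]triphenylphosphonium bromide F2. Heating F2 with 13 and Et3N in toluene would acylate the phenol to {2-[(2S)-7-benzyloxy-5-methoxyflavan-8-carbonyloxy]-6-methoxy-5-methyl-4-(triisopropylsilyloxy)benzyl}triphenylphosphonium bromide F3, whose ylide should attack the ester carbonyl in the same flask. The fallback comes back to the route at benzofuran 15.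

Step 7. Formylation may occur at the other ortho position, beside the silyloxy group, or the silyl group may be lost on prolonged heating. The fallback fixes the position by directed ortho-metalation and sets out from phenol 11. MOMCl and i-Pr2NEt in CH2Cl2 would give triisopropyl[3-methoxy-5-(methoxymethoxy)-2-methylphenoxy]silane F4. n-BuLi with TMEDA in THF at 0 °C should deprotonate only the carbon flanked by the two coordinating groups OMOM and OMe, giving [2-methoxy-6-(methoxymethoxy)-3-methyl-4-(triisopropylsilyloxy)phenyl]lithium F5. Quenching with DMF would give 2-methoxy-6-(methoxymethoxy)-3-methyl-4-(triisopropylsilyloxy)benzaldehyde F6. Mild acid (catalytic HCl in MeOH–THF, rt) would remove the chelation-activated MOM group while the aryl silyl ether stays. The fallback comes back to the route at salicylaldehyde 12.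

Step 3. Attack at C6 and double bromination may compete and give bromides that are hard to separate. The fallback introduces the carboxyl carbon directly and avoids the organolithium of step 4; it sets out from flavan 4. Vilsmeier–Haack formylation (POCl3, DMF, 0 to 60 °C) uses a bulkier and weaker electrophile that should stop at monosubstitution and discriminate better between C8 and C6. It would give the iminium salt N-{[(2S)-7-benzyloxy-5-methoxyflavan-8-yl]methylidene}-N-methylmethanaminium chloride F7, and aqueous NaOAc would hydrolyse this to (2S)-7-benzyloxy-5-methoxyflavan-8-carbaldehyde F8, the position being checkable by NOE between the formyl proton and the OCH2Ph group alone. Pinnick oxidation (NaClO2, NaH2PO4, 2-methyl-2-butene, t-BuOH–H2O, rt) would then give the acid. The fallback comes back to the route at acid 7.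

Further compounds
F1 | step 9 | 2-(hydroxymethyl)-3-methoxy-4-methyl-5-(triisopropylsilyloxy)phenol | COc1c(C)c(O[Si](C(C)C)(C(C)C)C(C)C)cc(O)c1CO
F2 | step 9 | [2-hydroxy-6-methoxy-5-methyl-4-(triisopropylsilyloxy)benzyl]triphenylphosphonium bromide | COc1c(C)c(O[Si](C(C)C)(C(C)C)C(C)C)cc(O)c1C[P+](c1ccccc1)(c1ccccc1)c1ccccc1.[Br-]
F3 | step 9 | {2-[(2S)-7-benzyloxy-5-methoxyflavan-8-carbonyloxy]-6-methoxy-5-methyl-4-(triisopropylsilyloxy)benzyl}triphenylphosphonium bromide | COc1cc(OCc5ccccc5)c(C(=O)Oc3cc(O[Si](C(C)C)(C(C)C)C(C)C)c(C)c(OC)c3C[P+](c3ccccc3)(c3ccccc3)c3ccccc3)c2c1CC[C@@H](c1ccccc1)O2.[Br-]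
F4 | step 7 | triisopropyl[3-methoxy-5-(methoxymethoxy)-2-methylphenoxy]silane | COCOc1cc(OC)c(C)c(O[Si](C(C)C)(C(C)C)C(C)C)c1
F5 | step 7 | [2-methoxy-6-(methoxymethoxy)-3-methyl-4-(triisopropylsilyloxy)phenyl]lithium | COCOc1cc(O[Si](C(C)C)(C(C)C)C(C)C)c(C)c(OC)c1[Li]
F6 | step 7 | 2-methoxy-6-(methoxymethoxy)-3-methyl-4-(triisopropylsilyloxy)benzaldehyde | COCOc1cc(O[Si](C(C)C)(C(C)C)C(C)C)c(C)c(OC)c1C=O
F7 | step 3 | N-{[(2S)-7-benzyloxy-5-methoxyflavan-8-yl]methylidene}-N-methylmethanaminium chloride | COc1cc(OCc3ccccc3)c(C=[N+](C)C)c2c1CC[C@@H](c1ccccc1)O2.[Cl-]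
F8 | step 3 | (2S)-7-benzyloxy-5-methoxyflavan-8-carbaldehyde | COc1cc(OCc3ccccc3)c(C=O)c2c1CC[C@@H](c1ccccc1)O2
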